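**Retrosynthetic overview**
- The target comes from its fully protected form (tert‑butyl acrylate, diphenylmethylene‑protected catechol) by one acidolysis.
- Key disconnection C7–C8 of the α‑ketol: a carbene‑generated acyl anion at the C8 aldehyde adds to the C7 methyl ketone (intramolecular crossed benzoin). It closes the carbocycle last and sets C6 and C7 together by dynamic kinetic resolution.
- C4a–C5: reductive Heck coupling of a 4‑bromo‑2H‑pyran‑3‑carbaldehyde with a 1‑acetylvinyl aryl ester, which brings in the aryl ester, C5–C7 and the methyl group.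
- The pyran ring is made first: acetylacrylate ester + 3‑chloropropanoyl chloride (Claisen acylation, O‑alkylation), then bromoformylation.
- Aryl acid from 2,3,4‑trimethoxy‑6‑methylbenzaldehyde. Ring order: dioxole (protecting ring), pyran ring, carbocycle.

The aminoindanol triazolium salt is used as the antipode that gives 7S; both antipodes are sold.

Nothing in this route has been run; conditions are proposals based on the named reaction types.

**Step 1**
Reactants: 1 2,3,4‑trimethoxy‑6‑methylbenzaldehyde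
Product: 2 2,3,4‑trihydroxy‑6‑methylbenzaldehyde
Conditions: BBr3 (4 equiv), CH2Cl2, −78 °C to rt; then H2O
Reagents that add atoms: none
Why: Lewis‑acid aryl methyl ether cleavage, in which boron complexes each ether oxygen and bromide removes the methyl group by SN2, frees all three phenols and leaves the aldehyde alone.

**Step 2**
Reactants: 2 2,3,4‑trihydroxy‑6‑methylbenzaldehyde
Product: 3 4‑hydroxy‑6‑methyl‑2,2‑diphenyl‑1,3‑benzodioxole‑5‑carbaldehyde
Conditions: Ph2CCl2 (1.2 equiv), Ph2O, 175 °C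
Reagents that add atoms: dichlorodiphenylmethane, ClC(Cl)(c1ccccc1)c1ccccc1
Why: Catechol ketalisation with a gem‑dichloride closes the five‑membered ketal on the 3‑ and 4‑hydroxyls, because the 2‑hydroxyl is tied up in a hydrogen bond to the ortho aldehyde.

**Step 3**
Reactants: 3 4‑hydroxy‑6‑methyl‑2,2‑diphenyl‑1,3‑benzodioxole‑5‑carbaldehyde
Product: 4 4‑methoxy‑6‑methyl‑2,2‑diphenyl‑1,3‑benzodioxole‑5‑carbaldehyde
Conditions: MeI, K2CO3, DMF, 40 °C
Reagents that add atoms: iodomethane, CI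
Why: Williamson ether synthesis on the only free (chelated) phenol gives the 2‑methoxy group of the target.

**Step 4**
Reactants: 4 4‑methoxy‑6‑methyl‑2,2‑diphenyl‑1,3‑benzodioxole‑5‑carbaldehyde
Product: 5 4‑methoxy‑6‑methyl‑2,2‑diphenyl‑1,3‑benzodioxole‑5‑carboxylic acid
Conditions: NaClO2, NaH2PO4, 2‑methylbut‑2‑ene, t‑BuOH/H2O, rt
Reagents that add atoms: sodium chlorite, [Na+].[O-]Cl=O
Why: Pinnick oxidation converts the hindered, electron‑rich aldehyde to the acid, while the alkene scavenges hypochlorous acid and so protects the arene and the ketal.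

**Step 5**
Reactants: 5 4‑methoxy‑6‑methyl‑2,2‑diphenyl‑1,3‑benzodioxole‑5‑carboxylic acid; 6 butane‑2,3‑dione
Product: 8 3‑oxobut‑1‑en‑2‑yl 4‑methoxy‑6‑methyl‑2,2‑diphenyl‑1,3‑benzodioxole‑5‑carboxylate, via aroyl chloride 7 (not isolated)
Conditions: (COCl)2, DMF (cat.), CH2Cl2, rt; evaporate; then 6 (3 equiv), Et3N, DMAP (cat.), THF, 0 °C to rt
Reagents that add atoms: oxalyl chloride, O=C(Cl)C(Cl)=O (its chlorine stands in intermediate 7 only; none of its atoms stay in 8)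
Why: Acid chloride formation followed by O‑acylation of the biacetyl enolate gives the captodative 1‑acetylvinyl ester, so the hindered aryl ester is made on an unhindered enolate oxygen before any stereocentre exists.

**Step 6**
Reactants: 9 2‑oxopropanal (methylglyoxal, 40 % in water); 10 tert‑butyl (triphenyl‑λ5‑phosphanylidene)acetate
Product: 11 tert‑butyl (2E)‑4‑oxopent‑2‑enoate
Conditions: CH2Cl2/H2O, rt
Reagents that add atoms: none
Why: Wittig olefination with a stabilised ylide attacks only the aldehyde of methylglyoxal and gives the E alkene that becomes the acrylate side chain.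

**Step 7**
Reactants: 11 tert‑butyl (2E)‑4‑oxopent‑2‑enoate; 12 3‑chloropropanoyl chloride
Product: 14 tert‑butyl (2E)‑3‑(4‑oxo‑3,4‑dihydro‑2H‑pyran‑6‑yl)prop‑2‑enoate, via chloro diketone 13 (not isolated)
Conditions: MgBr2·OEt2, i‑Pr2NEt, CH2Cl2, 0 °C to rt; crude, then K2CO3, acetone, 50 °C
Reagents that add atoms: none
Why: Soft‑enolisation Claisen C‑acylation of the only enolisable position (the methyl ketone) gives the 1,3‑diketone, whose distal enolate oxygen then displaces the primary chloride (6‑exo‑tet O‑alkylation, irreversible) to close the dihydropyranone.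

**Step 8**
Reactants: 14 tert‑butyl (2E)‑3‑(4‑oxo‑3,4‑dihydro‑2H‑pyran‑6‑yl)prop‑2‑enoate
Product: 16 tert‑butyl (2E)‑3‑(4‑bromo‑3‑formyl‑2H‑pyran‑6‑yl)prop‑2‑enoate, via iminium bromide 15 (not isolated)
Conditions: PBr3, DMF, CHCl3, 0 °C to rt; then aq. NaOAc
Reagents that add atoms: N,N‑dimethylformamide, CN(C)C=O; phosphorus tribromide, BrP(Br)Br; water, O
Why: Vilsmeier–Haack–Arnold bromoformylation turns the ketone carbonyl into the vinyl bromide and formylates the only α‑CH2 at the terminus of the derived 2H‑pyran dienol ether, giving the ring‑locked Z β‑bromo enal.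

**Step 9**
Reactants: 16 tert‑butyl (2E)‑3‑(4‑bromo‑3‑formyl‑2H‑pyran‑6‑yl)prop‑2‑enoate; 8 3‑oxobut‑1‑en‑2‑yl 4‑methoxy‑6‑methyl‑2,2‑diphenyl‑1,3‑benzodioxole‑5‑carboxylate
Product: 17 tert‑butyl (2E)‑3‑{3‑formyl‑4‑[2‑[(4‑methoxy‑6‑methyl‑2,2‑diphenyl‑1,3‑benzodioxole‑5‑carbonyl)oxy]‑3‑oxobutyl]‑2H‑pyran‑6‑yl}prop‑2‑enoate, racemic at the acyloxy carbon
Conditions: Pd(OAc)2 (5 mol %), PPh3 (10 mol %), HCO2H, Et3N, DMF, 60 °C
Reagents that add atoms: none
Why: Reductive Heck coupling (Cacchi‑type conjugate addition): zerovalent palladium inserts into the activated vinyl bromide, the vinyl group adds to the terminal CH2 of the captodative enone, and the resulting α‑keto alkylpalladium is reduced by formate instead of undergoing β‑hydride elimination, so the new C6 centre forms racemic.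

**Step 10**
Reactants: 17 racemic tert‑butyl (2E)‑3‑{3‑formyl‑4‑[2‑(aroyloxy)‑3‑oxobutyl]‑2H‑pyran‑6‑yl}prop‑2‑enoate
Product: 18 tert‑butyl (2E)‑3‑[(6R,7S)‑7‑hydroxy‑6‑[(4‑methoxy‑6‑methyl‑2,2‑diphenyl‑1,3‑benzodioxole‑5‑carbonyl)oxy]‑7‑methyl‑8‑oxo‑5,6,7,8‑tetrahydro‑1H‑isochromen‑3‑yl]prop‑2‑enoate (acyloxy and tertiary hydroxyl trans)
Conditions: cis‑2‑mesityl‑5a,10b‑dihydro‑4H,6H‑indeno[2,1‑b][1,2,4]triazolo[4,3‑d][1,4]oxazin‑2‑ium chloride (15 mol %) of the handedness that delivers 18, Cs2CO3 (30 mol %), THF, 25 °C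
Reagents that add atoms: none
Why: Proposed new method: the carbene adds to the aldehyde to give a Breslow‑type acyl anion equivalent that attacks the methyl ketone through a six‑membered transition state (intramolecular crossed benzoin), the chiral carbene fixing the ketone face (7S) while the (6R) enantiomer cyclises faster (acyloxy group pseudo‑equatorial and antiperiplanar to the forming C7–C8 bond, hydrogen‑bonded ketone oxygen pseudo‑equatorial, hence trans) and Cs2CO3 keeps C6 equilibrating through the ketone enolate, so both stereocentres come from one dynamic kinetic resolution; the closest known reaction type is the carbene‑catalysed intramolecular crossed benzoin with dynamic kinetic resolution of α‑substituted β‑keto esters.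

**Step 11**
Reactants: 18 tert‑butyl (2E)‑3‑[(6R,7S)‑7‑hydroxy‑6‑[(4‑methoxy‑6‑methyl‑2,2‑diphenyl‑1,3‑benzodioxole‑5‑carbonyl)oxy]‑7‑methyl‑8‑oxo‑5,6,7,8‑tetrahydro‑1H‑isochromen‑3‑yl]prop‑2‑enoate
Product: 19 (2E)‑3‑[(6R,7S)‑6‑[(3,4‑dihydroxy‑2‑methoxy‑6‑methylbenzoyl)oxy]‑7‑hydroxy‑7‑methyl‑8‑oxo‑5,6,7,8‑tetrahydro‑1H‑isochromen‑3‑yl]prop‑2‑enoic acid
Conditions: TFA/CH2Cl2/H2O (10:10:1), 0 °C to rt
Reagents that add atoms: none
Why: Acidolysis cleaves the tert‑butyl ester (loss of isobutene) and hydrolyses the diphenylmethylene ketal in one operation, while the hindered aryl ester, the vinylogous‑ester chromophore and both stereocentres (neither enolisable) are untouched.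

**Compound list**
1 | 2,3,4‑trimethoxy‑6‑methylbenzaldehyde | COc1cc(C)c(C=O)c(OC)c1OC | starting material
2 | 2,3,4‑trihydroxy‑6‑methylbenzaldehyde | Cc1cc(O)c(O)c(O)c1C=O | intermediate
3 | 4‑hydroxy‑6‑methyl‑2,2‑diphenyl‑1,3‑benzodioxole‑5‑carbaldehyde | Cc1cc2OC(c3ccccc3)(c3ccccc3)Oc2c(O)c1C=O | intermediate
4 | 4‑methoxy‑6‑methyl‑2,2‑diphenyl‑1,3‑benzodioxole‑5‑carbaldehyde | Cc1cc2OC(c3ccccc3)(c3ccccc3)Oc2c(OC)c1C=O | intermediate
5 | 4‑methoxy‑6‑methyl‑2,2‑diphenyl‑1,3‑benzodioxole‑5‑carboxylic acid | Cc1cc2OC(c3ccccc3)(c3ccccc3)Oc2c(OC)c1C(=O)O | intermediate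
6 | butane‑2,3‑dione | CC(=O)C(C)=O | starting material
7 | 4‑methoxy‑6‑methyl‑2,2‑diphenyl‑1,3‑benzodioxole‑5‑carbonyl chloride | Cc1cc2OC(c3ccccc3)(c3ccccc3)Oc2c(OC)c1C(Cl)=O | intermediate
8 | 3‑oxobut‑1‑en‑2‑yl 4‑methoxy‑6‑methyl‑2,2‑diphenyl‑1,3‑benzodioxole‑5‑carboxylate | Cc1cc2OC(c3ccccc3)(c3ccccc3)Oc2c(OC)c1C(=O)OC(=C)C(C)=O | intermediate
9 | 2‑oxopropanal (methylglyoxal) | CC(=O)C=O | starting material
10 | tert‑butyl (triphenyl‑λ5‑phosphanylidene)acetate | CC(C)(C)OC(=O)C=P(c1ccccc1)(c1ccccc1)c1ccccc1 | starting material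
11 | tert‑butyl (2E)‑4‑oxopent‑2‑enoate | CC(=O)/C=C/C(=O)OC(C)(C)C | intermediate
12 | 3‑chloropropanoyl chloride | ClCCC(Cl)=O | starting material
13 | tert‑butyl (2E)‑8‑chloro‑4,6‑dioxooct‑2‑enoate | ClCCC(=O)CC(=O)/C=C/C(=O)OC(C)(C)C | intermediate
14 | tert‑butyl (2E)‑3‑(4‑oxo‑3,4‑dihydro‑2H‑pyran‑6‑yl)prop‑2‑enoate | O=C1CCOC(/C=C/C(=O)OC(C)(C)C)=C1 | intermediate
15 | N‑{[4‑bromo‑6‑[(1E)‑3‑tert‑butoxy‑3‑oxoprop‑1‑en‑1‑yl]‑2H‑pyran‑3‑yl]methylidene}‑N‑methylmethanaminium bromide | C[N+](C)=CC1=C(Br)C=C(/C=C/C(=O)OC(C)(C)C)OC1.[Br-] | intermediate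
16 | tert‑butyl (2E)‑3‑(4‑bromo‑3‑formyl‑2H‑pyran‑6‑yl)prop‑2‑enoate | O=CC1=C(Br)C=C(/C=C/C(=O)OC(C)(C)C)OC1 | intermediate
17 | tert‑butyl (2E)‑3‑{3‑formyl‑4‑[2‑[(4‑methoxy‑6‑methyl‑2,2‑diphenyl‑1,3‑benzodioxole‑5‑carbonyl)oxy]‑3‑oxobutyl]‑2H‑pyran‑6‑yl}prop‑2‑enoate, racemic | O=CC1=C(CC(OC(=O)c2c(C)cc3OC(c4ccccc4)(c4ccccc4)Oc3c2OC)C(C)=O)C=C(/C=C/C(=O)OC(C)(C)C)OC1 | intermediate
18 | tert‑butyl (2E)‑3‑[(6R,7S)‑7‑hydroxy‑6‑[(4‑methoxy‑6‑methyl‑2,2‑diphenyl‑1,3‑benzodioxole‑5‑carbonyl)oxy]‑7‑methyl‑8‑oxo‑5,6,7,8‑tetrahydro‑1H‑isochromen‑3‑yl]prop‑2‑enoate | COc1c2OC(c3ccccc3)(c3ccccc3)Oc2cc(C)c1C(=O)O[C@@H]1CC2=C(COC(/C=C/C(=O)OC(C)(C)C)=C2)C(=O)[C@@]1(C)O | intermediate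
19 | (2E)‑3‑[(6R,7S)‑6‑[(3,4‑dihydroxy‑2‑methoxy‑6‑methylbenzoyl)oxy]‑7‑hydroxy‑7‑methyl‑8‑oxo‑5,6,7,8‑tetrahydro‑1H‑isochromen‑3‑yl]prop‑2‑enoic acid | COc1c(O)c(O)cc(C)c1C(=O)O[C@@H]1CC2=C(COC(/C=C/C(=O)O)=C2)C(=O)[C@@]1(C)O | target

**Step count**
Total: 11 steps. Longest linear sequence: 8 steps (steps 1, 2, 3, 4, 5, 9, 10, 11).

**Three steps most likely to fail**

Step 10 (benzoin with dynamic kinetic resolution). The risks are slow epimerisation at C6, loss of the aryl carboxylate by vinylogous E1cB elimination, aldol closure of the C6 enolate onto the aldehyde, and a sluggish electron‑rich (vinylogous formate) aldehyde. The fallback fixes C6 before ring closure instead of relying on epimerisation in the flask. It sets out from 16. Miyaura borylation (B2pin2, PdCl2(dppf), KOAc, dioxane, 80 °C) gives the pinacol boronate tert‑butyl (2E)‑3‑[3‑formyl‑4‑(4,4,5,5‑tetramethyl‑1,3,2‑dioxaborolan‑2‑yl)‑2H‑pyran‑6‑yl]prop‑2‑enoate F1. Rhodium‑catalysed conjugate addition of F1 to 8 with enantioselective protonation of the rhodium enolate (Rh(acac)(C2H4)2, the BINAP antipode that gives R, 2‑methoxyphenol as proton source, dioxane, 60 °C) gives the single enantiomer tert‑butyl (2E)‑3‑{3‑formyl‑4‑[(2R)‑2‑[(4‑methoxy‑6‑methyl‑2,2‑diphenyl‑1,3‑benzodioxole‑5‑carbonyl)oxy]‑3‑oxobutyl]‑2H‑pyran‑6‑yl}prop‑2‑enoate F2. F2 is cyclised with the same triazolium salt but with NaOAc, a base too weak to enolise C6, so the benzoin is a plain matched diastereoselective closure. The route is rejoined at 18.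

Step 9 (reductive Heck). The risks are β‑hydride elimination to the ordinary Heck diene and hydrodebromination of 16. The fallback separates C–C bond formation from hydride delivery and sets out from 16 and 8. A normal Mizoroki–Heck reaction (Pd(OAc)2, P(o‑tol)3, Et3N, MeCN, 70 °C) gives the dienyl enol ester tert‑butyl (2E)‑3‑{3‑formyl‑4‑[(1Z)‑2‑[(4‑methoxy‑6‑methyl‑2,2‑diphenyl‑1,3‑benzodioxole‑5‑carbonyl)oxy]‑3‑oxobut‑1‑en‑1‑yl]‑2H‑pyran‑6‑yl}prop‑2‑enoate F3; its alkene geometry does not matter. Chemoselective copper hydride 1,4‑reduction of the α‑acyloxy enone ([(Ph3P)CuH]6, wet toluene, rt) then gives 17, where the route is rejoined.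

Step 8 (bromoformylation of a vinylogous ester). The risks are formylation at the ring CH next to the enol ether carbon and loss of the tert‑butyl ester to HBr. The fallback builds the same β‑functionalised enal stepwise without phosphorus halides and sets out from 14. Condensation with N,N‑dimethylformamide dimethyl acetal (toluene, 90 °C) gives the enaminone tert‑butyl (2E)‑3‑{(3E)‑3‑[(dimethylamino)methylidene]‑4‑oxo‑3,4‑dihydro‑2H‑pyran‑6‑yl}prop‑2‑enoate F4. O‑Triflation of the vinylogous amide (Tf2O, 2,6‑lutidine, CH2Cl2, −78 °C) and hydrolysis of the iminium salt (aq. NaHCO3) give the triflate tert‑butyl (2E)‑3‑{3‑formyl‑4‑[(trifluoromethanesulfonyl)oxy]‑2H‑pyran‑6‑yl}prop‑2‑enoate F5. F5 takes the place of 16 in the reductive Heck coupling with 8, and the route is rejoined at 17.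

**Further compounds**
F1 | step 10 | tert‑butyl (2E)‑3‑[3‑formyl‑4‑(4,4,5,5‑tetramethyl‑1,3,2‑dioxaborolan‑2‑yl)‑2H‑pyran‑6‑yl]prop‑2‑enoate | O=CC1=C(B2OC(C)(C)C(C)(C)O2)C=C(/C=C/C(=O)OC(C)(C)C)OC1
F2 | step 10 | tert‑butyl (2E)‑3‑{3‑formyl‑4‑[(2R)‑2‑[(4‑methoxy‑6‑methyl‑2,2‑diphenyl‑1,3‑benzodioxole‑5‑carbonyl)oxy]‑3‑oxobutyl]‑2H‑pyran‑6‑yl}prop‑2‑enoate | O=CC1=C(C[C@@H](OC(=O)c2c(C)cc3OC(c4ccccc4)(c4ccccc4)Oc3c2OC)C(C)=O)C=C(/C=C/C(=O)OC(C)(C)C)OC1
F3 | step 9 | tert‑butyl (2E)‑3‑{3‑formyl‑4‑[(1Z)‑2‑[(4‑methoxy‑6‑methyl‑2,2‑diphenyl‑1,3‑benzodioxole‑5‑carbonyl)oxy]‑3‑oxobut‑1‑en‑1‑yl]‑2H‑pyran‑6‑yl}prop‑2‑enoate | O=CC1=C(/C=C(\OC(=O)c2c(C)cc3OC(c4ccccc4)(c4ccccc4)Oc3c2OC)C(C)=O)C=C(/C=C/C(=O)OC(C)(C)C)OC1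
F4 | step 8 | tert‑butyl (2E)‑3‑{(3E)‑3‑[(dimethylamino)methylidene]‑4‑oxo‑3,4‑dihydro‑2H‑pyran‑6‑yl}prop‑2‑enoate | CN(C)/C=C1\COC(/C=C/C(=O)OC(C)(C)C)=CC1=O
F5 | step 8 | tert‑butyl (2E)‑3‑{3‑formyl‑4‑[(trifluoromethanesulfonyl)oxy]‑2H‑pyran‑6‑yl}prop‑2‑enoate | O=CC1=C(OS(=O)(=O)C(F)(F)F)C=C(/C=C/C(=O)OC(C)(C)C)OC1
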